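**Retrosynthetic overview**

1. The arene, the only ring, is numbered C1 (side chain), C2 (OAc), C3 (OH), C4 (CH3), C5 (OH), C6 (H), with side chain C7(=CH2)–C8H(O-angeloyl)–prenyl. The feature used is that the C1 carbon substituent and the C2 oxygen are neighbours, while C3–O/C4–CH3/C5–O is the pattern of symmetric 2-methylresorcinol, so a C1–C2 aryne flanked by the C3 oxygen can take carbon at C1 and a masked oxygen at C2.
2. Endgame: the C3/C5 silyl ethers, the C2 acetate (from a C2–B bond via the phenol) and the C8 angelate are taken back to boronate carbinol 18.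
3. Key disconnection: C1–C7 and C2–B of 18 are formed in one flask from iodoaryl sulfonate 6 (aryne precursor), the alkoxide-bearing alkenylmagnesium 13 and isopropoxy pinacolborane 14.
4. 6 comes from 2-methylresorcinol (silylation, C–H borylation/oxidation, ortho-iodination, sulfonylation). 13 comes from acrolein (2-bromoacrolein, Brown allylboration setting C8 as S, cross-metathesis to the prenyl terminus, Br–Li–Mg exchange).
5. No ring is formed in the route; the arene is bought.

Key step: step 9

Assumption: boronate 18 is treated as the open pinacol ester with a free C8 hydroxyl; a reversible B–O contact from that hydroxyl is not expected to expel pinacol under the neutral work-up.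

**Route**

Step 1
Reactants: 1 2-methylresorcinol
Product: 2 1,3-bis(triisopropylsilyloxy)-2-methylbenzene
Conditions: TIPSCl, imidazole, DMF, 50 °C
Reagents that add atoms: chlorotriisopropylsilane, CC(C)[Si](Cl)(C(C)C)C(C)C
Why: Standard phenol silylation; TIPS is preferred to a smaller silyl group because the C3 silyl ether later sits beside a free C2 phenol (steps 11 and 12), where a small group could shift from O3 to O2, and because its bulk shields C2 of the aryne.

Step 2
Reactants: 2 1,3-bis(triisopropylsilyloxy)-2-methylbenzene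
Product: 4 4-methyl-3,5-bis(triisopropylsilyloxy)phenol, via arylboronate 3 (not isolated)
Conditions: [Ir(OMe)(cod)]2 (cat.), dtbpy, B2pin2, THF, 80 °C; then NaBO3·4H2O, THF/H2O, rt
Reagents that add atoms: sodium perborate NaBO3·4H2O (gives the new oxygen), [Na+].[Na+].O[B-]1(O)OO[B-](O)(O)OO1; bis(pinacolato)diboron (gives the boryl group of 3 only), CC1(C)OB(OC1(C)C)B1OC(C)(C)C(C)(C)O1
Why: Iridium-catalysed C–H borylation is sterically governed and the C–H para to the methyl group is the only one without an ortho substituent, and perborate then converts C–B into C–O by 1,2-aryl migration in the same flask.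

Step 3
Reactants: 4 4-methyl-3,5-bis(triisopropylsilyloxy)phenol
Product: 5 2-iodo-4-methyl-3,5-bis(triisopropylsilyloxy)phenol
Conditions: NIS (1.0 equiv), CH2Cl2, –40 → 0 °C, dark
Reagents that add atoms: N-iodosuccinimide, O=C1CCC(=O)N1I
Why: Electrophilic aromatic iodination in which the two open positions are equivalent by symmetry and both are activated by the free hydroxyl and the silyloxy groups, so only the degree of iodination has to be held by stoichiometry and temperature.

Step 4
Reactants: 5 2-iodo-4-methyl-3,5-bis(triisopropylsilyloxy)phenol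
Product: 6 2-iodo-4-methyl-3,5-bis(triisopropylsilyloxy)phenyl 4-chlorobenzenesulfonate
Conditions: 4-ClC6H4SO2Cl, Et3N, DMAP (cat.), CH2Cl2, 0 °C → rt
Reagents that add atoms: 4-chlorobenzenesulfonyl chloride, O=S(=O)(Cl)c1ccc(Cl)cc1
Why: Plain O-sulfonylation of the phenol, giving the leaving group on C1 next to the C2 iodide; the aryl silyl ethers are stable to amine base.

Step 5
Reactants: 7 acrolein
Product: 9 2-bromoacrolein, via 2,3-dibromopropanal 8 (not isolated)
Conditions: Br2, CH2Cl2, –78 → 0 °C; then Et3N, 0 °C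
Reagents that add atoms: bromine, BrBr
Why: Bromine addition to the alkene followed by amine-induced loss of HBr through the acidic α-hydrogen is the standard bromination–dehydrobromination route to an α-bromo enal.

Step 6
Reactants: 9 2-bromoacrolein
Product: 10 (S)-2-bromohexa-1,5-dien-3-ol
Conditions: (–)-Ipc2B(allyl) (reagent built on (+)-α-pinene, salt-free), Et2O/pentane, –100 → –78 °C; then NaOH, H2O2, 0 °C → rt
Reagents that add atoms: (–)-B-allyldiisopinocampheylborane, C=CCB([C@@H]1C[C@@H]2C[C@H]([C@H]1C)C2(C)C)[C@@H]1C[C@@H]2C[C@H]([C@H]1C)C2(C)C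
Why: Brown allylboration through a chair six-membered transition state, in which the isopinocampheyl groups from (+)-α-pinene deliver allyl to the Si face of the non-enolisable aldehyde; since the 1-bromovinyl group ranks above allyl, this gives the S carbinol (C8 of the target).

Step 7
Reactants: 10 (S)-2-bromohexa-1,5-dien-3-ol
Product: 11 (S)-2-bromo-6-methylhepta-1,5-dien-3-ol
Conditions: 2-methyl-2-butene (excess), second-generation Grubbs catalyst RuCl2(=CHPh)(PCy3)(H2IMes) (cat.), CH2Cl2, 40 °C
Reagents that add atoms: 2-methyl-2-butene, CC=C(C)C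
Why: Olefin cross-metathesis of the monosubstituted terminal alkene with 2-methyl-2-butene installs the trisubstituted prenyl terminus and releases propene, while the 1,1-disubstituted electron-poor bromoalkene is not engaged and the stereocentre is untouched.

Step 8
Reactants: 11 (S)-2-bromo-6-methylhepta-1,5-dien-3-ol
Product: 13 [(3S)-3-(bromomagnesiooxy)-6-methylhepta-1,5-dien-2-yl]magnesium bromide, via dilithio species 12 (not isolated)
Conditions: t-BuLi (3.0 equiv), Et2O, –78 °C; then MgBr2·OEt2 (2.1 equiv), –78 → –20 °C; solution used directly in step 9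
Reagents that add atoms: magnesium bromide etherate MgBr2·OEt2, Br[Mg]Br.CCOCC; tert-butyllithium (gives the lithium of 12 only), [Li]C(C)(C)C
Why: O-deprotonation followed by bromine–lithium exchange (the third equivalent destroys tert-butyl bromide) gives the 2-lithio allylic alkoxide, whose oxide is not a leaving group so no allene forms, and transmetalation to magnesium tempers its basicity; C8 is not touched.

Step 9
Reactants: 6 2-iodo-4-methyl-3,5-bis(triisopropylsilyloxy)phenyl 4-chlorobenzenesulfonate; 13 [(3S)-3-(bromomagnesiooxy)-6-methylhepta-1,5-dien-2-yl]magnesium bromide; 14 2-isopropoxy-4,4,5,5-tetramethyl-1,3,2-dioxaborolane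
Product: 18 (S)-2-[4-methyl-2-(4,4,5,5-tetramethyl-1,3,2-dioxaborolan-2-yl)-3,5-bis(triisopropylsilyloxy)phenyl]-6-methylhepta-1,5-dien-3-ol, via C2-magnesiated aryl sulfonate 15 (not isolated), via 3-silyloxyaryne 16 (not isolated), via C2-arylmagnesium adduct 17 (not isolated)
Conditions: 6, i-PrMgCl·LiCl (1.05 equiv), THF, –78 °C; add 13 (1.5 equiv), –78 → 0 °C; then 14 (3 equiv), –78 °C → rt; aq. NH4Cl
Reagents that add atoms: isopropylmagnesium chloride–lithium chloride i-PrMgCl·LiCl (gives the MgCl of 15 only), CC(C)[Mg]Cl.[Li+].[Cl-]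
Why: Iodine–magnesium exchange at C2 gives 15, which on warming expels the 4-chlorobenzenesulfonate from C1 to release aryne 16; the alkenyl C–Mg bond of 13 adds across the C1–C2 triple bond and the C2 arylmagnesium 17 so formed is captured at boron of 14 with loss of isopropoxide, so that C1–C7 and C2–B are made in one flask. The closest known reaction type is aryne generation from 2-iodoaryl sulfonates with i-PrMgCl, addition of Grignard reagents to 3-oxygenated arynes and electrophilic quench of the resulting arylmagnesium; only the magnesium alkoxide carried by the nucleophile is new to the substrate. No ring is closed and no stereocentre is created; C8 travels as its alkoxide, which cannot be lost by β-elimination from the alkenyl metal and is not epimerised. The step needs carbon at C1 and metal at C2: the inductively withdrawing C3 silyloxy group polarises and distorts the aryne so that the nucleophile attacks the remote terminus C1 and the carbanion develops at C2 next to oxygen, the TIPS bulk adds a steric bias in the same sense, and the weaker opposing pull of the C5 oxygen is outweighed. It also needs the carbon and not the oxygen of 13 to add, which the much higher nucleophilicity of the C–Mg bond should secure, and the exchange must be complete at –78 °C before 13 is added so that 13 is not spent on iodine–magnesium exchange.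

Step 10
Reactants: 18 (S)-2-[4-methyl-2-(4,4,5,5-tetramethyl-1,3,2-dioxaborolan-2-yl)-3,5-bis(triisopropylsilyloxy)phenyl]-6-methylhepta-1,5-dien-3-ol; 19 angelic acid
Product: 21 (S)-2-[4-methyl-2-(4,4,5,5-tetramethyl-1,3,2-dioxaborolan-2-yl)-3,5-bis(triisopropylsilyloxy)phenyl]-6-methylhepta-1,5-dien-3-yl (Z)-2-methylbut-2-enoate, via mixed anhydride 20 (not isolated)
Conditions: 19, 2,4,6-Cl3C6H2COCl, Et3N, toluene, rt; then 18, toluene, 75 °C (no DMAP)
Reagents that add atoms: 2,4,6-trichlorobenzoyl chloride (gives the aroyl part of 20 only), O=C(Cl)c1c(Cl)cc(Cl)cc1Cl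
Why: Yamaguchi esterification through the mixed anhydride, run without a nucleophilic amine catalyst so that the Z geometry of the angeloyl unit is kept; acylation occurs at oxygen with retention at C8, and the boronate keeps the C2 oxygen masked.

Step 11
Reactants: 21 (S)-2-[4-methyl-2-(4,4,5,5-tetramethyl-1,3,2-dioxaborolan-2-yl)-3,5-bis(triisopropylsilyloxy)phenyl]-6-methylhepta-1,5-dien-3-yl (Z)-2-methylbut-2-enoate
Product: 22 (S)-2-[2-hydroxy-4-methyl-3,5-bis(triisopropylsilyloxy)phenyl]-6-methylhepta-1,5-dien-3-yl (Z)-2-methylbut-2-enoate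
Conditions: NaBO3·4H2O, THF/H2O, 0 °C → rt
Reagents that add atoms: sodium perborate NaBO3·4H2O, [Na+].[Na+].O[B-]1(O)OO[B-](O)(O)OO1
Why: Ipso-hydroxylation of the arylboronate by hydroperoxide addition to boron and 1,2-aryl shift, under conditions mild enough for the hindered angelate, the two alkenes and the TIPS ethers.

Step 12
Reactants: 22 (S)-2-[2-hydroxy-4-methyl-3,5-bis(triisopropylsilyloxy)phenyl]-6-methylhepta-1,5-dien-3-yl (Z)-2-methylbut-2-enoate
Product: 23 (S)-2-[2-acetoxy-4-methyl-3,5-bis(triisopropylsilyloxy)phenyl]-6-methylhepta-1,5-dien-3-yl (Z)-2-methylbut-2-enoate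
Conditions: Ac2O, pyridine, DMAP (cat.), CH2Cl2, 0 °C → rt
Reagents that add atoms: acetic anhydride, CC(=O)OC(C)=O
Why: DMAP-catalysed acetylation of the only free hydroxyl, the C2 phenol, which is why the acetate can go onto O2 alone.

Step 13
Reactants: 23 (S)-2-[2-acetoxy-4-methyl-3,5-bis(triisopropylsilyloxy)phenyl]-6-methylhepta-1,5-dien-3-yl (Z)-2-methylbut-2-enoate
Product: 24 (S)-2-(2-acetoxy-3,5-dihydroxy-4-methylphenyl)-6-methylhepta-1,5-dien-3-yl (Z)-2-methylbut-2-enoate (target)
Conditions: HF·pyridine, pyridine, THF, 0 °C → rt; Me3SiOMe quench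
Reagents that add atoms: none
Why: Fluoride-mediated cleavage of the two aryl silyl ethers in a buffered, slightly acidic medium, chosen so that no phenoxide is formed and the acetate should stay on O2 rather than move to the freed O3; both esters and both alkenes tolerate these conditions.

**Compound list**

1 | 2-methylresorcinol | Cc1c(O)cccc1O | starting material
2 | 1,3-bis(triisopropylsilyloxy)-2-methylbenzene | Cc1c(O[Si](C(C)C)(C(C)C)C(C)C)cccc1O[Si](C(C)C)(C(C)C)C(C)C | intermediate
3 | 2-[4-methyl-3,5-bis(triisopropylsilyloxy)phenyl]-4,4,5,5-tetramethyl-1,3,2-dioxaborolane | Cc1c(O[Si](C(C)C)(C(C)C)C(C)C)cc(B2OC(C)(C)C(C)(C)O2)cc1O[Si](C(C)C)(C(C)C)C(C)C | intermediate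
4 | 4-methyl-3,5-bis(triisopropylsilyloxy)phenol | Cc1c(O[Si](C(C)C)(C(C)C)C(C)C)cc(O)cc1O[Si](C(C)C)(C(C)C)C(C)C | intermediate
5 | 2-iodo-4-methyl-3,5-bis(triisopropylsilyloxy)phenol | Cc1c(O[Si](C(C)C)(C(C)C)C(C)C)cc(O)c(I)c1O[Si](C(C)C)(C(C)C)C(C)C | intermediate
6 | 2-iodo-4-methyl-3,5-bis(triisopropylsilyloxy)phenyl 4-chlorobenzenesulfonate | Cc1c(O[Si](C(C)C)(C(C)C)C(C)C)cc(OS(=O)(=O)c2ccc(Cl)cc2)c(I)c1O[Si](C(C)C)(C(C)C)C(C)C | intermediate
7 | acrolein | C=CC=O | starting material
8 | 2,3-dibromopropanal (racemic) | O=CC(Br)CBr | intermediate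
9 | 2-bromoacrolein | C=C(Br)C=O | intermediate
10 | (S)-2-bromohexa-1,5-dien-3-ol | C=C(Br)[C@H](CC=C)O | intermediate
11 | (S)-2-bromo-6-methylhepta-1,5-dien-3-ol | C=C(Br)[C@H](CC=C(C)C)O | intermediate
12 | lithium (3S)-2-lithio-6-methylhepta-1,5-dien-3-olate | C=C([Li])[C@H](CC=C(C)C)O[Li] | intermediate
13 | [(3S)-3-(bromomagnesiooxy)-6-methylhepta-1,5-dien-2-yl]magnesium bromide | C=C([Mg]Br)[C@H](CC=C(C)C)O[Mg]Br | intermediate
14 | 2-isopropoxy-4,4,5,5-tetramethyl-1,3,2-dioxaborolane (isopropoxy pinacolborane) | CC(C)OB1OC(C)(C)C(C)(C)O1 | starting material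
15 | 2-(chloromagnesio)-4-methyl-3,5-bis(triisopropylsilyloxy)phenyl 4-chlorobenzenesulfonate | Cc1c(O[Si](C(C)C)(C(C)C)C(C)C)cc(OS(=O)(=O)c2ccc(Cl)cc2)c([Mg]Cl)c1O[Si](C(C)C)(C(C)C)C(C)C | intermediate
16 | 4-methyl-3,5-bis(triisopropylsilyloxy)benzyne (triple bond between C1 and C2) | CC1=C(O[Si](C(C)C)(C(C)C)C(C)C)C#CC=C1O[Si](C(C)C)(C(C)C)C(C)C | intermediate
17 | bromomagnesium (3S)-2-[2-(bromomagnesio)-4-methyl-3,5-bis(triisopropylsilyloxy)phenyl]-6-methylhepta-1,5-dien-3-olate | C=C(c1cc(O[Si](C(C)C)(C(C)C)C(C)C)c(C)c(O[Si](C(C)C)(C(C)C)C(C)C)c1[Mg]Br)[C@H](CC=C(C)C)O[Mg]Br | intermediate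
18 | (S)-2-[4-methyl-2-(4,4,5,5-tetramethyl-1,3,2-dioxaborolan-2-yl)-3,5-bis(triisopropylsilyloxy)phenyl]-6-methylhepta-1,5-dien-3-ol | C=C(c1cc(O[Si](C(C)C)(C(C)C)C(C)C)c(C)c(O[Si](C(C)C)(C(C)C)C(C)C)c1B1OC(C)(C)C(C)(C)O1)[C@H](CC=C(C)C)O | intermediate
19 | angelic acid, (Z)-2-methylbut-2-enoic acid | C/C=C(/C)C(=O)O | starting material
20 | (Z)-2-methylbut-2-enoic 2,4,6-trichlorobenzoic anhydride | C/C=C(/C)C(=O)OC(=O)c1c(Cl)cc(Cl)cc1Cl | intermediate
21 | (S)-2-[4-methyl-2-(4,4,5,5-tetramethyl-1,3,2-dioxaborolan-2-yl)-3,5-bis(triisopropylsilyloxy)phenyl]-6-methylhepta-1,5-dien-3-yl (Z)-2-methylbut-2-enoate | C=C(c1cc(O[Si](C(C)C)(C(C)C)C(C)C)c(C)c(O[Si](C(C)C)(C(C)C)C(C)C)c1B1OC(C)(C)C(C)(C)O1)[C@H](CC=C(C)C)OC(=O)/C(C)=C\C | intermediate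
22 | (S)-2-[2-hydroxy-4-methyl-3,5-bis(triisopropylsilyloxy)phenyl]-6-methylhepta-1,5-dien-3-yl (Z)-2-methylbut-2-enoate | C=C(c1cc(O[Si](C(C)C)(C(C)C)C(C)C)c(C)c(O[Si](C(C)C)(C(C)C)C(C)C)c1O)[C@H](CC=C(C)C)OC(=O)/C(C)=C\C | intermediate
23 | (S)-2-[2-acetoxy-4-methyl-3,5-bis(triisopropylsilyloxy)phenyl]-6-methylhepta-1,5-dien-3-yl (Z)-2-methylbut-2-enoate | C=C(c1cc(O[Si](C(C)C)(C(C)C)C(C)C)c(C)c(O[Si](C(C)C)(C(C)C)C(C)C)c1OC(C)=O)[C@H](CC=C(C)C)OC(=O)/C(C)=C\C | intermediate
24 | (S)-2-(2-acetoxy-3,5-dihydroxy-4-methylphenyl)-6-methylhepta-1,5-dien-3-yl (Z)-2-methylbut-2-enoate, CNP0147405.1 | C=C(c1cc(O)c(C)c(O)c1OC(C)=O)[C@H](CC=C(C)C)OC(=O)/C(C)=C\C | target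

**Step count**

Total: 13 steps. Longest linear sequence: 9 steps (steps 1–4 then 9–13; the side-chain branch, steps 5–8 then 9–13, is equally long).

**Steps most likely to fail**

Step 9. The crowded, alkoxide-bearing alkenylmagnesium may add too slowly, so that the aryne is lost to oligomerisation or isopropyl transfer, or the flanked C2 magnesium may be protonated before it is borylated. The fallback avoids the aryne and forms C1–C7 by cross-coupling; it sets out from phenol 4 and dilithio species 12 and comes back at acetate 23. Phenol 4 is oxygenated at one of its equivalent ortho positions with IBX in DMF and the o-quinone is reduced in the same flask with Na2S2O4 to 4-methyl-3,5-bis(triisopropylsilyloxy)benzene-1,2-diol F1. The less hindered hydroxyl, the one flanked by C6–H, is triflated with PhNTf2/Et3N to give 2-hydroxy-4-methyl-3,5-bis(triisopropylsilyloxy)phenyl trifluoromethanesulfonate F2, and the remaining hydroxyl is acetylated (Ac2O, pyridine, DMAP) to 2-acetoxy-4-methyl-3,5-bis(triisopropylsilyloxy)phenyl trifluoromethanesulfonate F3. In parallel 12 is quenched with Bu3SnCl to (S)-6-methyl-2-(tributylstannyl)hepta-1,5-dien-3-ol F4. Stille coupling of F3 with F4 under neutral conditions (Pd(PPh3)4, CuCl, LiCl, DMSO, 60 °C) should give (S)-2-[2-acetoxy-4-methyl-3,5-bis(triisopropylsilyloxy)phenyl]-6-methylhepta-1,5-dien-3-ol F5, and Yamaguchi angeloylation of F5 under the conditions of step 10 leads to 23.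

Step 10. Acylation of the hindered allylic carbinol next to the boronate may be slow, and long heating of the activated angeloyl unit invites Z to E isomerisation to the tiglate. The fallback builds the Z alkene on the ester instead of transferring it; it sets out from 18 and comes back at 21. Carbinol 18 is esterified with 2-[bis(2,2,2-trifluoroethoxy)phosphoryl]propanoic acid (DCC, DMAP, CH2Cl2) to (S)-2-[4-methyl-2-(4,4,5,5-tetramethyl-1,3,2-dioxaborolan-2-yl)-3,5-bis(triisopropylsilyloxy)phenyl]-6-methylhepta-1,5-dien-3-yl 2-[bis(2,2,2-trifluoroethoxy)phosphoryl]propanoate F6. Still–Gennari olefination of F6 with acetaldehyde (KN(SiMe3)2, 18-crown-6, THF, –78 °C) should then give the Z-trisubstituted enoate 21.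

Step 11. Oxidation of the doubly ortho-flanked boronate may be sluggish, leaving time for protodeboronation, for perborate attack on the angelate or for a silyl shift to the new phenoxide. The fallback removes boron before any ester is present and tells the two oxygens apart by acidity; it sets out from 18 and comes back at 23. Boronate 18 is oxidised with NaOH/H2O2 in THF at 0 °C to (S)-2-[2-hydroxy-4-methyl-3,5-bis(triisopropylsilyloxy)phenyl]-6-methylhepta-1,5-dien-3-ol F7. The phenol alone is acetylated (Ac2O 1.05 equiv, Et3N, CH2Cl2, –20 °C, no DMAP) to (S)-2-[2-acetoxy-4-methyl-3,5-bis(triisopropylsilyloxy)phenyl]-6-methylhepta-1,5-dien-3-ol F5, the compound also reached in the first fallback, and angeloylation as in step 10 gives 23.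

**Further compounds**

F1 | step 9 | 4-methyl-3,5-bis(triisopropylsilyloxy)benzene-1,2-diol | Cc1c(O[Si](C(C)C)(C(C)C)C(C)C)cc(O)c(O)c1O[Si](C(C)C)(C(C)C)C(C)C
F2 | step 9 | 2-hydroxy-4-methyl-3,5-bis(triisopropylsilyloxy)phenyl trifluoromethanesulfonate | Cc1c(O[Si](C(C)C)(C(C)C)C(C)C)cc(OS(=O)(=O)C(F)(F)F)c(O)c1O[Si](C(C)C)(C(C)C)C(C)C
F3 | step 9 | 2-acetoxy-4-methyl-3,5-bis(triisopropylsilyloxy)phenyl trifluoromethanesulfonate | Cc1c(O[Si](C(C)C)(C(C)C)C(C)C)cc(OS(=O)(=O)C(F)(F)F)c(OC(C)=O)c1O[Si](C(C)C)(C(C)C)C(C)C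
F4 | step 9 | (S)-6-methyl-2-(tributylstannyl)hepta-1,5-dien-3-ol | C=C([Sn](CCCC)(CCCC)CCCC)[C@H](CC=C(C)C)O
F5 | step 9 | (S)-2-[2-acetoxy-4-methyl-3,5-bis(triisopropylsilyloxy)phenyl]-6-methylhepta-1,5-dien-3-ol | C=C(c1cc(O[Si](C(C)C)(C(C)C)C(C)C)c(C)c(O[Si](C(C)C)(C(C)C)C(C)C)c1OC(C)=O)[C@H](CC=C(C)C)O
F6 | step 10 | (S)-2-[4-methyl-2-(4,4,5,5-tetramethyl-1,3,2-dioxaborolan-2-yl)-3,5-bis(triisopropylsilyloxy)phenyl]-6-methylhepta-1,5-dien-3-yl 2-[bis(2,2,2-trifluoroethoxy)phosphoryl]propanoate | C=C(c1cc(O[Si](C(C)C)(C(C)C)C(C)C)c(C)c(O[Si](C(C)C)(C(C)C)C(C)C)c1B1OC(C)(C)C(C)(C)O1)[C@H](CC=C(C)C)OC(=O)C(C)P(=O)(OCC(F)(F)F)OCC(F)(F)F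
F7 | step 11 | (S)-2-[2-hydroxy-4-methyl-3,5-bis(triisopropylsilyloxy)phenyl]-6-methylhepta-1,5-dien-3-ol | C=C(c1cc(O[Si](C(C)C)(C(C)C)C(C)C)c(C)c(O[Si](C(C)C)(C(C)C)C(C)C)c1O)[C@H](CC=C(C)C)O
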